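Ring B of the target, the 1,2-dihydronaphthalene ring C1–C2–C3–C4–C4a–C8a, is cut at C1–C2 (aryl-bearing CH to the CH that carries CH2OH) and at C4–C4a (vinylic CH to fused benzene ring A). Both bonds are made in one acid-mediated [3+3] annulation: a chiral phosphoric acid converts a p-hydroxybenzhydrol into its p-quinone methide, the enol of an α-formyl ester adds at C1, and a second formyl group then closes onto C4a with loss of water. The step exploits that C1 is para to the free phenol of the pendant ring and that C4a is para to the free C7 hydroxyl of ring A. The precursors are a diarylmethanol and diethyl 2,3-diformylsuccinate; its spare formyl group is a traceless activator.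

Key step: step 3

Remarks and assumptions
- Numbering used throughout: C1 = sp3 carbon bearing the pendant aryl group, C2 = carbon bearing CH2OH, C3 = carbon bearing CHO, C4 = vinylic CH, C4a/C8a = ring-fusion carbons, C7–OH and C6–OMe on ring A. In this numbering the target is (1S,2R), trans.
- The TRIP enantiomer is chosen by trial to leave open the face of the quinone methide that gives the C1 configuration of the target.
- Compound 8 is drawn as the dialdehyde; it is a mixture of enol and cyclic hemiacetal tautomers, all of which converge in step 3.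

Step 1
Reactants: 1 4-bromo-2-methoxyphenol; 2 isovanillin (3-hydroxy-4-methoxybenzaldehyde)
Product: 5 (3-hydroxy-4-methoxyphenyl)(4-hydroxy-3-methoxyphenyl)methanol (racemic), via lithium 4-lithio-2-methoxyphenolate 3 (not isolated), via sodium 5-formyl-2-methoxyphenolate 4 (not isolated)
Conditions: 1: n-BuLi (1.0 equiv), then t-BuLi (2.1 equiv), THF, −78 °C; 2: NaH (1.05 equiv), THF, 0 °C; add 4 to 3, −78 °C → rt; aq NH4Cl
Reagents that add atoms: none
Why: 1,2-Addition of an aryllithium to an aldehyde: bromine–lithium exchange on the lithium phenolate of 1 gives dianion 3, whose aryl carbon adds to the carbonyl of the phenolate-masked aldehyde 4; the carbinol centre is formed racemic, which is immaterial because it becomes sp2 in step 3.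

Step 2
Reactants: 6 diethyl succinate
Product: 8 diethyl 2,3-diformylsuccinate, via diethyl 2-formylsuccinate 7 (not isolated)
Conditions: HCO2Et (6 equiv), NaOEt (2.5 equiv), Et2O, 0 °C → rt; then cold 1 M HCl
Reagents that add atoms: ethyl formate, CCOC=O
Why: Twofold crossed Claisen condensation (C-formylation of both α-carbons with ethyl formate), driven by deprotonation of each new α-formyl ester; no stereocentre matters because both methine carbons are enolised.

Step 3
Reactants: 5 (3-hydroxy-4-methoxyphenyl)(4-hydroxy-3-methoxyphenyl)methanol; 8 diethyl 2,3-diformylsuccinate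
Product: 11 diethyl (1S)-2-formyl-7-hydroxy-1-(4-hydroxy-3-methoxyphenyl)-6-methoxy-1,2-dihydronaphthalene-2,3-dicarboxylate (both C2 epimers), via p-quinone methide 9 (not isolated), via open-chain adduct 10 (not isolated)
Conditions: 8 (2 equiv), TRIP (10 mol %, whichever enantiomer delivers (1S)-11), CH2Cl2, 0 °C → rt; then HFIP, TsOH·H2O (20 mol %), 40 °C
Reagents that add atoms: none
Why: The phosphoric acid dehydrates 5 to the p-quinone methide 9 and, hydrogen-bonded both to its carbonyl oxygen and to the enol OH of 8, steers the 1,6-conjugate addition that forms C1–C2 (adduct 10); the added TsOH/HFIP then protonates the enolised formyl group on C3, whose carbon (C4) is attacked by the arene carbon para to the free hydroxyl (Friedel–Crafts hydroxyalkylation, C4a–C4), and loss of water gives the C3=C4 double bond. The closest known reaction types are the chiral-phosphoric-acid-catalysed conjugate addition/cyclodehydration of β-dicarbonyl enols with quinone methides generated in situ from hydroxybenzhydrols, and the Bradsher-type cyclodehydration of γ-aryl-α-formyl esters to 3,4-dihydro-2-naphthoates. Ring B is the only ring closed, by a 6-exo-trig attack of the arene on the formyl carbon. C1 is the only stereocentre that must be controlled and is set by the catalyst through the face of 9 that it leaves open; the quaternary C2 forms as both epimers, which is harmless because step 4 erases it. The step needs (a) C- rather than O-alkylation and a single alkylation, favoured by the soft enol carbon and an excess of 8, (b) closure on the 3-hydroxy-4-methoxyphenyl ring rather than on the pendant ring, favoured because only that ring has a free OH para to a carbon ortho to C1 (the ortho carbons of the pendant ring are meta to its OH) and the acid is kept mild, and (c) six- rather than five-membered closure, since only the formyl group on C3 reaches the arene through a six-membered transition state. Furan formation from the 1,4-dialdehyde unit, the usual fate of 8 in acid, is blocked once C2 is quaternary.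

Step 4
Reactants: 11 diethyl (1S)-2-formyl-7-hydroxy-1-(4-hydroxy-3-methoxyphenyl)-6-methoxy-1,2-dihydronaphthalene-2,3-dicarboxylate
Product: 12 diethyl (1S,2R)-7-hydroxy-1-(4-hydroxy-3-methoxyphenyl)-6-methoxy-1,2-dihydronaphthalene-2,3-dicarboxylate (trans)
Conditions: NaOEt (3 equiv), EtOH, 0 °C → rt, argon; AcOH quench
Reagents that add atoms: none
Why: Retro-Claisen deformylation of the non-enolisable α-formyl ester by ethoxide gives ethyl formate and an ester dienolate that is protonated at C2, and reversible deprotonation under the same base lets C2 settle in the thermodynamically favoured 1,2-trans arrangement (aryl and ester pseudoaxial), so C2 is set by equilibration relative to the fixed C1.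

Step 5
Reactants: 12 diethyl (1S,2R)-7-hydroxy-1-(4-hydroxy-3-methoxyphenyl)-6-methoxy-1,2-dihydronaphthalene-2,3-dicarboxylate
Product: 13 [(1S,2R)-7-hydroxy-1-(4-hydroxy-3-methoxyphenyl)-3-(hydroxymethyl)-6-methoxy-1,2-dihydronaphthalen-2-yl]methanol
Conditions: i-Bu2AlH (8 equiv), THF, −78 → 0 °C; aq KNaC4H4O6
Reagents that add atoms: none
Why: Hydride reduction of both esters to primary alcohols with an aluminium hydride that reduces the conjugated ester in the 1,2 sense; the phenols are carried as aluminium phenoxides and neither stereocentre is touched.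

Step 6
Reactants: 13 [(1S,2R)-7-hydroxy-1-(4-hydroxy-3-methoxyphenyl)-3-(hydroxymethyl)-6-methoxy-1,2-dihydronaphthalen-2-yl]methanol
Product: 14 (3R,4S)-6-hydroxy-4-(4-hydroxy-3-methoxyphenyl)-3-(hydroxymethyl)-7-methoxy-3,4-dihydronaphthalene-2-carbaldehyde
Conditions: activated MnO2 (15 equiv), EtOAc, rt, argon, dark
Reagents that add atoms: none
Why: Chemoselective allylic oxidation with MnO2: only the hydroxymethyl group on C3 is allylic (on the styrenic C3=C4 bond) and is oxidised to the enal, whereas the saturated primary alcohol on C2 and both stereocentres are left alone.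

Compound list
1 | 4-bromo-2-methoxyphenol | COc1cc(Br)ccc1O | starting material
2 | isovanillin (3-hydroxy-4-methoxybenzaldehyde) | COc1ccc(C=O)cc1O | starting material
3 | lithium 4-lithio-2-methoxyphenolate | [Li]c1ccc([O-])c(OC)c1.[Li+] | intermediate
4 | sodium 5-formyl-2-methoxyphenolate | COc1ccc(C=O)cc1[O-].[Na+] | intermediate
5 | (3-hydroxy-4-methoxyphenyl)(4-hydroxy-3-methoxyphenyl)methanol, racemic | COc1ccc(C(O)c2ccc(O)c(OC)c2)cc1O | intermediate
6 | diethyl succinate | CCOC(=O)CCC(=O)OCC | starting material
7 | diethyl 2-formylsuccinate | CCOC(=O)CC(C=O)C(=O)OCC | intermediate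
8 | diethyl 2,3-diformylsuccinate (tautomer mixture) | CCOC(=O)C(C=O)C(C=O)C(=O)OCC | intermediate
9 | 4-[(3-hydroxy-4-methoxyphenyl)methylidene]-2-methoxycyclohexa-2,5-dien-1-one (p-quinone methide) | COC1=CC(=Cc2ccc(OC)c(O)c2)C=CC1=O | intermediate
10 | diethyl 2,3-diformyl-2-[(R)-(3-hydroxy-4-methoxyphenyl)(4-hydroxy-3-methoxyphenyl)methyl]butanedioate (C2 and C3 unassigned) | COc1cc([C@H](C(C=O)(C(=O)OCC)C(C=O)C(=O)OCC)c2ccc(OC)c(O)c2)ccc1O | intermediate
11 | diethyl (1S)-2-formyl-7-hydroxy-1-(4-hydroxy-3-methoxyphenyl)-6-methoxy-1,2-dihydronaphthalene-2,3-dicarboxylate (both C2 epimers) | COc1cc([C@H]2c3cc(O)c(OC)cc3C=C(C(=O)OCC)C2(C=O)C(=O)OCC)ccc1O | intermediate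
12 | diethyl (1S,2R)-7-hydroxy-1-(4-hydroxy-3-methoxyphenyl)-6-methoxy-1,2-dihydronaphthalene-2,3-dicarboxylate | COc1cc([C@H]2c3cc(O)c(OC)cc3C=C(C(=O)OCC)[C@@H]2C(=O)OCC)ccc1O | intermediate
13 | [(1S,2R)-7-hydroxy-1-(4-hydroxy-3-methoxyphenyl)-3-(hydroxymethyl)-6-methoxy-1,2-dihydronaphthalen-2-yl]methanol | COc1cc([C@H]2c3cc(O)c(OC)cc3C=C(CO)[C@@H]2CO)ccc1O | intermediate
14 | (3R,4S)-6-hydroxy-4-(4-hydroxy-3-methoxyphenyl)-3-(hydroxymethyl)-7-methoxy-3,4-dihydronaphthalene-2-carbaldehyde | COc1cc([C@H]2c3cc(O)c(OC)cc3C=C(C=O)[C@@H]2CO)ccc1O | target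

Total step count: 6. Longest linear sequence: 5 steps (step 1, then steps 3, 4, 5 and 6; step 2 supplies the second partner of the convergent key step).

Steps most likely to fail

Step 3. The catalyst may discriminate the two faces of the quinone methide poorly, because its two aryl-type substituents differ only in the placement of OH and OMe. In addition, part of the material may close onto the pendant ring (para to its OMe) or stall at the open-chain adduct. The fallback gives up catalyst control and resolves. It sets out from 5 and 8, which would be combined with achiral diphenyl phosphate in CH2Cl2 and then TsOH·H2O in HFIP, passing through the racemic open-chain adduct F1 to the racemic 2-formyl diester F2. Deformylation with NaOEt in EtOH as in step 4 would give the racemic trans diester F3. Preparative chromatography on an amylose tris(3,5-dimethylphenylcarbamate) phase would separate 12 from its enantiomer F4. The fallback returns to the route at 12.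

Step 6. The free, electron-rich phenols may be oxidised on the MnO2 surface (quinone methide formation and oligomerisation), or the dihydronaphthalene may be dehydrogenated to the naphthalene. The fallback masks the phenols before the redox steps. It sets out from 12, which would be silylated (TBSCl, imidazole, DMF) to the bis-silyl diester F5. Reduction with i-Bu2AlH would give the bis-silyl diol F6, and MnO2 in CH2Cl2 the bis-silyl enal F7. HF·pyridine in THF at 0 °C would then free both phenols. The fallback returns to the route at 14.

Step 1. The phenolate salts may be too poorly soluble for clean addition, proton transfer may quench the aryllithium, or 5 may ionise and oligomerise during isolation. The fallback uses protected partners. It sets out from 1 and 2, which would be silylated (TBSCl, imidazole, DMF) to tert-butyl(4-bromo-2-methoxyphenoxy)dimethylsilane F8 and 3-(tert-butyldimethylsilyloxy)-4-methoxybenzaldehyde F9. Bromine–lithium exchange on F8 (t-BuLi, THF, −78 °C) would give the aryllithium F10, which adds to F9 to give the bis-silyl carbinol F11. Bu4NF buffered with AcOH in THF at 0 °C would remove both silyl groups. The fallback returns to the route at 5.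

Further compounds
F1 | step 3 | racemic diethyl 2,3-diformyl-2-[(3-hydroxy-4-methoxyphenyl)(4-hydroxy-3-methoxyphenyl)methyl]butanedioate | COc1cc(C(C(C=O)(C(=O)OCC)C(C=O)C(=O)OCC)c2ccc(OC)c(O)c2)ccc1O
F2 | step 3 | racemic diethyl 2-formyl-7-hydroxy-1-(4-hydroxy-3-methoxyphenyl)-6-methoxy-1,2-dihydronaphthalene-2,3-dicarboxylate | COc1cc(C2c3cc(O)c(OC)cc3C=C(C(=O)OCC)C2(C=O)C(=O)OCC)ccc1O
F3 | step 3 | racemic trans diester (1:1 mixture of 12 and its enantiomer) | COc1cc([C@H]2c3cc(O)c(OC)cc3C=C(C(=O)OCC)[C@@H]2C(=O)OCC)ccc1O.COc1cc([C@@H]2c3cc(O)c(OC)cc3C=C(C(=O)OCC)[C@H]2C(=O)OCC)ccc1O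
F4 | step 3 | diethyl (1R,2S)-7-hydroxy-1-(4-hydroxy-3-methoxyphenyl)-6-methoxy-1,2-dihydronaphthalene-2,3-dicarboxylate (enantiomer of 12) | COc1cc([C@@H]2c3cc(O)c(OC)cc3C=C(C(=O)OCC)[C@H]2C(=O)OCC)ccc1O
F5 | step 6 | bis(tert-butyldimethylsilyl) ether of 12, same configuration | COc1cc([C@H]2c3cc(O[Si](C)(C)C(C)(C)C)c(OC)cc3C=C(C(=O)OCC)[C@@H]2C(=O)OCC)ccc1O[Si](C)(C)C(C)(C)C
F6 | step 6 | bis(tert-butyldimethylsilyl) ether of 13, same configuration | COc1cc([C@H]2c3cc(O[Si](C)(C)C(C)(C)C)c(OC)cc3C=C(CO)[C@@H]2CO)ccc1O[Si](C)(C)C(C)(C)C
F7 | step 6 | bis(tert-butyldimethylsilyl) ether of 14, same configuration | COc1cc([C@H]2c3cc(O[Si](C)(C)C(C)(C)C)c(OC)cc3C=C(C=O)[C@@H]2CO)ccc1O[Si](C)(C)C(C)(C)C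
F8 | step 1 | tert-butyl(4-bromo-2-methoxyphenoxy)dimethylsilane | COc1cc(Br)ccc1O[Si](C)(C)C(C)(C)C
F9 | step 1 | 3-(tert-butyldimethylsilyloxy)-4-methoxybenzaldehyde | COc1ccc(C=O)cc1O[Si](C)(C)C(C)(C)C
F10 | step 1 | [4-(tert-butyldimethylsilyloxy)-3-methoxyphenyl]lithium | [Li]c1ccc(O[Si](C)(C)C(C)(C)C)c(OC)c1
F11 | step 1 | [3-(tert-butyldimethylsilyloxy)-4-methoxyphenyl][4-(tert-butyldimethylsilyloxy)-3-methoxyphenyl]methanol, racemic | COc1ccc(C(O)c2ccc(O[Si](C)(C)C(C)(C)C)c(OC)c2)cc1O[Si](C)(C)C(C)(C)C
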